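**Plan**
- Retrosynthesis: the aryl ether bond O1–C8a of ring C is cut first and the aryl ketone bond C4–C4a next (flavanone numbering). This leaves a ring A aryl bromide and a three-carbon Weinreb amide; the bromide is cut at the C6–CH bond and the amide at C2–C3.
- Forward: ring A is dressed first (side chain at C6, bromine at C4a), and the C2–C3–C4 unit is made separately. One pot then joins C4 to C4a and closes ring C through a C8–C8a aryne, and a global deprotection ends the route.
- Enabling feature: C8 carries chlorine next to the C7 methoxy group (an o-chloroanisole), and C8a–H is the only hydrogen of ring A. The derived C8–C8a aryne is flanked by C7–OMe and by C4a, which holds the C4–C3–C2–O tether, so oxygen goes to C8a and hydrogen to C8.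
- Helpers: the C4 ketone stays masked as the Weinreb tetrahedral adduct while base is present; chlorine leaves as LiCl; the C5 methyl ether and three benzyl ethers come off in the last step.
- Stereochemistry: the (R) side-chain centre comes from an iridium-catalysed asymmetric hydrogenation. C2 and C3 (R,R, anti) come from an auxiliary-controlled anti-glycolate aldol and are carried through because the C2–O bond is never broken.

Key step: step 7

Remark: the sense of induction in step 2 (iridium catalyst) and step 5 (titanium aldol) is assigned from the usual models; if a first run shows the opposite sense, the mirror-image ligand or auxiliary is used.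

**Step 1**
Reactants: 1 1-chloro-2,4-dimethoxybenzene; 2 1-[4-(benzyloxy)phenyl]ethan-1-one
Product: 5 1-chloro-3-{1-[4-(benzyloxy)phenyl]ethenyl}-2,4-dimethoxybenzene, via aryllithium 3 (not isolated), via tertiary carbinol 4 (not isolated)
Conditions: n-BuLi, THF, −20 → 0 °C; CeCl3 (anhydrous), −78 °C; 2, −78 → 0 °C; then p-TsOH·H2O (1.5 eq), toluene, 50 °C
Reagents that add atoms: none
Why: Directed ortho-metalation takes the C–H between the two methoxy groups (chlorine is not exchanged at this temperature), the CeCl3-modified aryllithium adds to the enolisable ketone, and the doubly benzylic tertiary carbinol loses water by acid-promoted E1 dehydration to the 1,1-diarylethene; no stereocentre is formed.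

**Step 2**
Reactants: 5 1-chloro-3-{1-[4-(benzyloxy)phenyl]ethenyl}-2,4-dimethoxybenzene
Product: 6 1-chloro-3-{(1R)-1-[4-(benzyloxy)phenyl]ethyl}-2,4-dimethoxybenzene
Conditions: [Ir(cod)(L)]BArF (1 mol %; L = (S)-4-tert-butyl-2-[2-(diphenylphosphino)phenyl]-2-oxazoline, BArF = tetrakis[3,5-bis(trifluoromethyl)phenyl]borate), H2 (5 bar), CH2Cl2, rt
Reagents that add atoms: none
Why: Iridium-catalysed asymmetric hydrogenation of a 1,1-diarylethene with an N,P ligand should set the (R) benzylic centre, because the 2,6-dimethoxyaryl ring is twisted out of the alkene plane while the 4-benzyloxyphenyl ring is coplanar, so the catalyst sees two very different aryl groups; aryl chloride and benzyl ether are inert to the homogeneous catalyst.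

**Step 3**
Reactants: 6 1-chloro-3-{(1R)-1-[4-(benzyloxy)phenyl]ethyl}-2,4-dimethoxybenzene
Product: 7 1-bromo-3-{(1R)-1-[4-(benzyloxy)phenyl]ethyl}-5-chloro-2,4-dimethoxybenzene
Conditions: NBS (1.05 eq), MeCN, 0 °C → rt, dark
Reagents that add atoms: N-bromosuccinimide, O=C1CCC(=O)N1Br
Why: Electrophilic aromatic bromination should go to the one free ring A position that is ortho to one methoxy group and para to the other (the future C4a), since the other free position is meta to both and the anisole-type ring is much less activated.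

**Step 4**
Reactants: 8 (4S)-4-benzyl-1,3-oxazolidine-2-thione; 9 (benzyloxy)acetyl chloride
Product: 10 (4S)-4-benzyl-3-[(benzyloxy)acetyl]-1,3-oxazolidine-2-thione
Conditions: Et3N, DMAP (cat.), CH2Cl2, 0 °C → rt
Reagents that add atoms: none
Why: N-acylation of the oxazolidinethione with an acid chloride gives the N-glycolyl imide used for auxiliary-controlled aldol chemistry.

**Step 5**
Reactants: 10 (4S)-4-benzyl-3-[(benzyloxy)acetyl]-1,3-oxazolidine-2-thione; 11 4-(benzyloxy)benzaldehyde
Product: 13 (4S)-4-benzyl-3-{(2R,3R)-2-(benzyloxy)-3-[4-(benzyloxy)phenyl]-3-hydroxypropanoyl}-1,3-oxazolidine-2-thione, via titanium enolate 12 (not isolated)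
Conditions: TiCl4 (1.1 eq), i-Pr2NEt (1.1 eq), CH2Cl2, −78 °C; then 11 pre-mixed with TiCl4 (2 eq each), −78 °C; aq. NH4Cl
Reagents that add atoms: none
Why: In this anti-selective glycolate aldol of a titanium enolate of an N-glycolyl oxazolidinethione (Crimmins type), the aldehyde activated by external TiCl4 cannot bind the enolate titanium, so an open transition state should give the 2,3-anti adduct, and the benzyl group of the sulfur-chelated (Z)-enolate shields one face to set C2 as (R) and hence C3 as (R).

**Step 6**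
Reactants: 13 (4S)-4-benzyl-3-{(2R,3R)-2-(benzyloxy)-3-[4-(benzyloxy)phenyl]-3-hydroxypropanoyl}-1,3-oxazolidine-2-thione
Product: 14 (2R,3R)-2-(benzyloxy)-3-[4-(benzyloxy)phenyl]-3-hydroxy-N-methoxy-N-methylpropanamide
Conditions: MeNH(OMe)·HCl, imidazole, CH2Cl2, rt
Reagents that add atoms: N,O-dimethylhydroxylamine hydrochloride, CNOC.Cl
Why: The activated N-acyl oxazolidinethione undergoes direct aminolysis to the Weinreb amide under near-neutral conditions, without protection of the β-hydroxyl and without touching either stereocentre.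

**Step 7**
Reactants: 7 1-bromo-3-{(1R)-1-[4-(benzyloxy)phenyl]ethyl}-5-chloro-2,4-dimethoxybenzene; 14 (2R,3R)-2-(benzyloxy)-3-[4-(benzyloxy)phenyl]-3-hydroxy-N-methoxy-N-methylpropanamide
Product: 19 (2R,3R)-3-(benzyloxy)-2-[4-(benzyloxy)phenyl]-6-{(1R)-1-[4-(benzyloxy)phenyl]ethyl}-5,7-dimethoxy-2,3-dihydro-4H-chromen-4-one, via aryllithium 15 (not isolated), via tetrahedral adduct 16 (not isolated), via aryne 17 (not isolated), via lithiated chromane adduct 18 (not isolated)
Conditions: 7 (1.1 eq), t-BuLi (2.2 eq), THF, −78 °C; lithium alkoxide of 14 (14 + LiTMP, 1.0 eq, THF, −78 °C), −78 → −40 °C; LiTMP (2.5 eq, pre-formed in THF), −78 → 0 °C; inverse quench into AcOH/THF, −78 °C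
Reagents that add atoms: none
Why: Proposed new method: Br/Li exchange at C4a gives aryllithium 15, which adds to the Weinreb amide of the lithium alkoxide of 14 to form the chelated tetrahedral adduct 16 (known type: acylation of an aryllithium with a Weinreb amide, whose N-methoxy-N-methyl hemiaminal alkoxide persists until work-up). LiTMP then removes C8a–H, the only ring A proton, which is acidified by the C8 chlorine and directed by the neighbouring α-amino alkoxide; loss of LiCl gives the C8–C8a aryne 17, and the C2 lithium alkoxide adds to C8a to close ring C through the O1–C8a bond (closest known type: base-induced benzyne cyclisation of a haloarene alkoxide, the o-haloanisole cine-substitution made intramolecular). The ring closes in a 6-exo mode on the in-plane π bond of the aryne, with C8a inside the new ring and C8 outside. No new stereocentre survives, since the hemiaminal carbon C4 of 18 returns to the ketone on acidic quench; C2 and C3 keep the configuration of 14 because the C2–O bond is not broken and C3–H is not acidic while C4 is sp3. Regioselectivity is secured twice: the C7 methoxy group beside C8 polarises the aryne so that the nucleophile bonds to the distal carbon C8a and the charge (lithium held by OMe) sits on C8, and the three-atom tether from C4a can reach only C8a; the C8 hydrogen comes from the quench. The needed chemoselectivity is that no ketone exists while base is present, which shuts off retro-aldol and C3 epimerisation, and that LiTMP is too hindered to add to the aryne.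

**Step 8**
Reactants: 19 (2R,3R)-3-(benzyloxy)-2-[4-(benzyloxy)phenyl]-6-{(1R)-1-[4-(benzyloxy)phenyl]ethyl}-5,7-dimethoxy-2,3-dihydro-4H-chromen-4-one
Product: 20 (2R,3R)-3,5-dihydroxy-2-(4-hydroxyphenyl)-6-[(1R)-1-(4-hydroxyphenyl)ethyl]-7-methoxy-2,3-dihydro-4H-chromen-4-one
Conditions: BCl3 (8 eq), pentamethylbenzene (10 eq), CH2Cl2, −78 → 0 °C; H2O work-up
Reagents that add atoms: none
Why: BCl3 with pentamethylbenzene as cation scavenger should cleave the three benzyl ethers, and chelation between the C4 carbonyl and the peri C5 methoxy group directs the selective demethylation at C5, while the unchelated C7 methyl ether and the three stereocentres are left alone.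

**Compound list**
1 | 1-chloro-2,4-dimethoxybenzene | COc1ccc(Cl)c(OC)c1 | starting material
2 | 1-[4-(benzyloxy)phenyl]ethan-1-one | CC(=O)c1ccc(OCc2ccccc2)cc1 | starting material
3 | (3-chloro-2,6-dimethoxyphenyl)lithium | [Li]c1c(OC)ccc(Cl)c1OC | intermediate
4 | 1-[4-(benzyloxy)phenyl]-1-(3-chloro-2,6-dimethoxyphenyl)ethan-1-ol (racemic) | CC(O)(c1ccc(OCc2ccccc2)cc1)c1c(OC)ccc(Cl)c1OC | intermediate
5 | 1-chloro-3-{1-[4-(benzyloxy)phenyl]ethenyl}-2,4-dimethoxybenzene | C=C(c1ccc(OCc2ccccc2)cc1)c1c(OC)ccc(Cl)c1OC | intermediate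
6 | 1-chloro-3-{(1R)-1-[4-(benzyloxy)phenyl]ethyl}-2,4-dimethoxybenzene | COc1ccc(Cl)c(OC)c1[C@H](C)c1ccc(OCc2ccccc2)cc1 | intermediate
7 | 1-bromo-3-{(1R)-1-[4-(benzyloxy)phenyl]ethyl}-5-chloro-2,4-dimethoxybenzene | COc1c(Cl)cc(Br)c(OC)c1[C@H](C)c1ccc(OCc2ccccc2)cc1 | intermediate
8 | (4S)-4-benzyl-1,3-oxazolidine-2-thione | S=C1N[C@@H](Cc2ccccc2)CO1 | starting material
9 | (benzyloxy)acetyl chloride | O=C(Cl)COCc1ccccc1 | starting material
10 | (4S)-4-benzyl-3-[(benzyloxy)acetyl]-1,3-oxazolidine-2-thione | S=C1N(C(=O)COCc2ccccc2)[C@@H](Cc2ccccc2)CO1 | intermediate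
11 | 4-(benzyloxy)benzaldehyde | O=Cc1ccc(OCc2ccccc2)cc1 | starting material
12 | trichlorotitanium (Z)-enolate of 10 | Cl[Ti](Cl)(Cl)O/C(=C\OCc1ccccc1)N1[C@@H](Cc2ccccc2)COC1=S | intermediate
13 | (4S)-4-benzyl-3-{(2R,3R)-2-(benzyloxy)-3-[4-(benzyloxy)phenyl]-3-hydroxypropanoyl}-1,3-oxazolidine-2-thione | S=C1N(C(=O)[C@H](OCc2ccccc2)[C@@H](c2ccc(OCc3ccccc3)cc2)O)[C@@H](Cc2ccccc2)CO1 | intermediate
14 | (2R,3R)-2-(benzyloxy)-3-[4-(benzyloxy)phenyl]-3-hydroxy-N-methoxy-N-methylpropanamide | CON(C)C(=O)[C@H](OCc1ccccc1)[C@@H](c1ccc(OCc2ccccc2)cc1)O | intermediate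
15 | (3-{(1R)-1-[4-(benzyloxy)phenyl]ethyl}-5-chloro-2,4-dimethoxyphenyl)lithium | COc1c(Cl)cc([Li])c(OC)c1[C@H](C)c1ccc(OCc2ccccc2)cc1 | intermediate
16 | dilithium alkoxide of the N-methoxy-N-methyl hemiaminal from 15 and 14 (tetrahedral adduct, C4 configuration not defined, other centres as in 7 and 14) | COc1c(Cl)cc(C(O[Li])(N(C)OC)[C@H](OCc2ccccc2)[C@@H](c2ccc(OCc3ccccc3)cc2)O[Li])c(OC)c1[C@H](C)c1ccc(OCc2ccccc2)cc1 | intermediate
17 | C8–C8a aryne derived from 16 by loss of LiCl | COC1=C([C@H](C)c2ccc(OCc3ccccc3)cc2)C(OC)=C(C(O[Li])(N(C)OC)[C@H](OCc2ccccc2)[C@@H](c2ccc(OCc3ccccc3)cc2)O[Li])C#C1 | intermediate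
18 | C8-lithiated chromane bearing the lithium hemiaminal alkoxide at C4 (ring-closed adduct) | COc1c([Li])c2c(c(OC)c1[C@H](C)c1ccc(OCc3ccccc3)cc1)C(O[Li])(N(C)OC)[C@H](OCc1ccccc1)[C@@H](c1ccc(OCc3ccccc3)cc1)O2 | intermediate
19 | (2R,3R)-3-(benzyloxy)-2-[4-(benzyloxy)phenyl]-6-{(1R)-1-[4-(benzyloxy)phenyl]ethyl}-5,7-dimethoxy-2,3-dihydro-4H-chromen-4-one | COc1cc2c(c(OC)c1[C@H](C)c1ccc(OCc3ccccc3)cc1)C(=O)[C@H](OCc1ccccc1)[C@@H](c1ccc(OCc3ccccc3)cc1)O2 | intermediate
20 | (2R,3R)-3,5-dihydroxy-2-(4-hydroxyphenyl)-6-[(1R)-1-(4-hydroxyphenyl)ethyl]-7-methoxy-2,3-dihydro-4H-chromen-4-one | COc1cc2c(c(O)c1[C@H](C)c1ccc(O)cc1)C(=O)[C@H](O)[C@@H](c1ccc(O)cc1)O2 | target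

**Count**
Total steps: 8. Longest linear sequence: 5 steps (1 → 2 → 3 → 7 → 8, or 4 → 5 → 6 → 7 → 8).

**Steps most likely to fail**

Step 7 (proposed new method). The tetrahedral adduct may collapse or lose its N-methoxy group under LiTMP before the aryne forms, which would expose the ketone to retro-aldol and C3 epimerisation. Lithiation at C8a may also be too slow next to the crowded hemiaminal carbon, and the base may attack the benzylic ether positions. The fallback sets out from 7 and 14 and returns at 19, and divides the one-pot into known operations at the alcohol oxidation level. Aryllithium 15 is added to the lithium alkoxide of 14 and the mixture is quenched at −78 °C to give (2R,3R)-2-(benzyloxy)-3-[4-(benzyloxy)phenyl]-1-(3-{(1R)-1-[4-(benzyloxy)phenyl]ethyl}-5-chloro-2,4-dimethoxyphenyl)-3-hydroxypropan-1-one F1. NaBH4 (MeOH/THF, 0 °C) reduces it to the corresponding (1RS,2R,3R)-propane-1,3-diol F2, and both C1 epimers are carried on. LiTMP (3.5 eq, THF, −78 → 0 °C) then converts the o-chloroanisole unit into the same C8–C8a aryne, which the C2 alkoxide captures in a classical benzyne cyclisation to give the chroman-4-ol corresponding to 19 (C4 epimers, C2 and C3 as in 19) F3. Dess–Martin periodinane (CH2Cl2, rt) oxidises C4–OH to ketone 19.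

Step 5. The open transition state may give poor anti/syn or facial selectivity with the electron-rich aromatic aldehyde, and the benzylic titanium alkoxide may ionise under excess TiCl4. The fallback sets out from 9 and 11 and returns at 14, and replaces the auxiliary by a reagent-controlled Mukaiyama aldol. Acid chloride 9 is treated with EtSH and Et3N to give S-ethyl 2-(benzyloxy)ethanethioate F4. LDA and Me3SiCl (THF, −78 °C) convert it into (Z)-[2-(benzyloxy)-1-(ethylsulfanyl)ethenyl]oxy(trimethyl)silane F5. Reaction of F5 with 11 under Sn(OTf)2, Bu2Sn(OAc)2 and the enantiomer of 1-methyl-2-[(1-naphthylamino)methyl]pyrrolidine that leads to the (2R,3R) adduct (CH2Cl2, −78 °C) gives the anti adduct S-ethyl (2R,3R)-2-(benzyloxy)-3-[4-(benzyloxy)phenyl]-3-hydroxypropanethioate F6. MeNH(OMe)·HCl with i-PrMgCl (THF, −20 °C) turns F6 into Weinreb amide 14.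

Step 2. Enantioface discrimination may be poor, or hydrogenation of the hindered alkene slow, since both aryl groups carry oxygen substituents. The fallback sets out from 5 and returns at 6, and replaces asymmetric catalysis by resolution. Non-selective hydrogenation with [Ir(cod)(PCy3)(py)]PF6 (H2, CH2Cl2, rt) gives racemic 1-chloro-3-{1-[4-(benzyloxy)phenyl]ethyl}-2,4-dimethoxybenzene F7. The enantiomers are separated by preparative supercritical-fluid chromatography on an amylose-based chiral phase, and the (R)-enantiomer is 6.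

**Further compounds**
F1 | step 7 | (2R,3R)-2-(benzyloxy)-3-[4-(benzyloxy)phenyl]-1-(3-{(1R)-1-[4-(benzyloxy)phenyl]ethyl}-5-chloro-2,4-dimethoxyphenyl)-3-hydroxypropan-1-one | COc1c(Cl)cc(C(=O)[C@H](OCc2ccccc2)[C@@H](c2ccc(OCc3ccccc3)cc2)O)c(OC)c1[C@H](C)c1ccc(OCc2ccccc2)cc1
F2 | step 7 | (1RS,2R,3R)-2-(benzyloxy)-3-[4-(benzyloxy)phenyl]-1-(3-{(1R)-1-[4-(benzyloxy)phenyl]ethyl}-5-chloro-2,4-dimethoxyphenyl)propane-1,3-diol | COc1c(Cl)cc(C(O)[C@H](OCc2ccccc2)[C@@H](c2ccc(OCc3ccccc3)cc2)O)c(OC)c1[C@H](C)c1ccc(OCc2ccccc2)cc1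
F3 | step 7 | chroman-4-ol corresponding to 19 (C4 epimers, C2 and C3 as in 19) | COc1cc2c(c(OC)c1[C@H](C)c1ccc(OCc3ccccc3)cc1)C(O)[C@H](OCc1ccccc1)[C@@H](c1ccc(OCc3ccccc3)cc1)O2
F4 | step 5 | S-ethyl 2-(benzyloxy)ethanethioate | CCSC(=O)COCc1ccccc1
F5 | step 5 | (Z)-[2-(benzyloxy)-1-(ethylsulfanyl)ethenyl]oxy(trimethyl)silane | CCS/C(O[Si](C)(C)C)=C\OCc1ccccc1
F6 | step 5 | S-ethyl (2R,3R)-2-(benzyloxy)-3-[4-(benzyloxy)phenyl]-3-hydroxypropanethioate | CCSC(=O)[C@H](OCc1ccccc1)[C@@H](c1ccc(OCc2ccccc2)cc1)O
F7 | step 2 | racemic 1-chloro-3-{1-[4-(benzyloxy)phenyl]ethyl}-2,4-dimethoxybenzene | COc1ccc(Cl)c(OC)c1C(C)c1ccc(OCc2ccccc2)cc1
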